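**Plan**

- Cuts: the C2–C7 bond (hydroxymethyl, cross-coupling), the C4–O bond (propanoate, with inversion), the bonds C1–C2 and C2–C3 that hold ring carbon C2 (removed as a dihalocarbene, C1 and C3 rejoined to a five-membered ring), the acyl–O bond at C6, the enoate C=C (Wittig), then C6–O and C5–isopropyl back to a 4-silyloxycyclopentenone.
- Enabling feature: C2, the carbon carrying C7, sits between the C1 carbonyl and the olefinic C3–H, which is where a dihalocarbene carbon ends up after adding to a cyclopentanone enol ether C1=C3. The other five ring atoms (C1, C6, C5, C4, C3) form a 3-isopropylcyclopentanone oxygenated on both carbons next to the isopropyl carbon.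
- Forward order: the five-membered ring is bought; isopropyl and the C6 oxygen are added; the separately made side-chain acid is esterified on; the ring grows to six members; the C4 propanoate is installed; C7 is coupled; the side-chain silyl ether is removed.
- Stereochemistry: C4 is the (R)-silyloxy carbon of the cyclopentenone; isopropyl adds anti to it (C5); the enol ether is oxidised anti to isopropyl (C6); C4 is inverted in the Mitsunobu step to give the cis C4/C5 relation. The ring expansion creates no stereocentre.

Key step: step 7

Remark: ring atoms carry the numbering of the final cyclohexenone throughout (C1 carbonyl, C2 bearing C7, C3 olefinic CH, C4 propanoate carbon, C5 isopropyl carbon, C6 enoate-bearing carbon); it is assumed that compounds 1, 2, 5 and 19 are purchased as such.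

**Route**

Step 1
Reactants: 1 (tert-butyldiphenylsilyloxy)acetaldehyde; 2 ethyl 2-(triphenylphosphoranylidene)propanoate
Product: 3 ethyl (E)-4-(tert-butyldiphenylsilyloxy)-2-methylbut-2-enoate
Conditions: CH2Cl2, rt
Reagents that add atoms: none
Why: Wittig olefination with a stabilised alpha-methyl ylide, which reacts reversibly enough to give the trisubstituted (E)-enoate with the ester trans to the silyloxymethyl group.

Step 2
Reactants: 3 ethyl (E)-4-(tert-butyldiphenylsilyloxy)-2-methylbut-2-enoate
Product: 4 (E)-4-(tert-butyldiphenylsilyloxy)-2-methylbut-2-enoic acid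
Conditions: LiOH, THF/MeOH/H2O, rt; then 1 M HCl to pH 3
Reagents that add atoms: lithium hydroxide, [Li+].[OH-]
Why: Saponification of the ethyl ester by hydroxide (acyl substitution), to which the primary tert-butyldiphenylsilyl ether and the double-bond geometry are inert at room temperature.

Step 3
Reactants: 5 (R)-4-(tert-butyldimethylsilyloxy)cyclopent-2-en-1-one; 6 isopropylmagnesium chloride
Product: 7 (3R,4R)-4-(tert-butyldimethylsilyloxy)-3-isopropyl-1-(trimethylsilyloxy)cyclopent-1-ene (isopropyl trans to the silyloxy group), carried on crude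
Conditions: CuBr·SMe2 (10 mol %), TMSCl, THF, −78 °C; Et3N, pentane, cold aq. NaHCO3
Reagents that add atoms: chlorotrimethylsilane, C[Si](C)(C)Cl
Why: TMSCl-accelerated copper-catalysed conjugate addition of the Grignard reagent, in which isopropyl is delivered to the enone face opposite the C4 silyloxy group (setting the future C5 centre trans to it) and the enolate is silylated as it forms, which fixes the enol ether on the future C6 side and suppresses E1cB loss of the silyloxy group.

Step 4
Reactants: 7 (3R,4R)-4-(tert-butyldimethylsilyloxy)-3-isopropyl-1-(trimethylsilyloxy)cyclopent-1-ene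
Product: 10 (2R,3R,4R)-4-(tert-butyldimethylsilyloxy)-2-hydroxy-3-isopropylcyclopentan-1-one, via siloxy epoxide 8 (not isolated), via alpha-silyloxy ketone 9 (not isolated)
Conditions: mCPBA, NaHCO3, CH2Cl2, −20 to 0 °C; then citric acid, MeOH, rt
Reagents that add atoms: 3-chloroperoxybenzoic acid, O=C(OO)c1cccc(Cl)c1
Why: Rubottom oxidation: the peracid epoxidises the enol ether on the face opposite the adjacent isopropyl group, the siloxy epoxide opens with 1,4-silyl shift to the alpha-silyloxy ketone and mild acidic methanolysis removes only the trimethylsilyl group, so the new carbinol centre (future C6) is trans to isopropyl, which is also the thermodynamically preferred arrangement.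

Step 5
Reactants: 10 (2R,3R,4R)-4-(tert-butyldimethylsilyloxy)-2-hydroxy-3-isopropylcyclopentan-1-one; 4 (E)-4-(tert-butyldiphenylsilyloxy)-2-methylbut-2-enoic acid
Product: 11 (1R,2R,3R)-3-(tert-butyldimethylsilyloxy)-2-isopropyl-5-oxocyclopentyl (E)-4-(tert-butyldiphenylsilyloxy)-2-methylbut-2-enoate
Conditions: EDC·HCl, DMAP (20 mol %), CH2Cl2, 0 °C to rt
Reagents that add atoms: none
Why: Steglich esterification under near-neutral carbodiimide/DMAP activation, suited to a secondary alpha-hydroxy ketone whose beta-silyloxy group would not survive basic acylation, with an acid that has no alpha-hydrogen and therefore cannot form a ketene or lose its E geometry.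

Step 6
Reactants: 11 (1R,2R,3R)-3-(tert-butyldimethylsilyloxy)-2-isopropyl-5-oxocyclopentyl (E)-4-(tert-butyldiphenylsilyloxy)-2-methylbut-2-enoate
Product: 12 trimethylsilyl enol ether of 11 directed toward the ring CH2 (enol double bond between future C1 and C3; the three stereocentres unchanged)
Conditions: TMSCl (excess), LiN(iPr)2 (LDA, commercial solution), THF, −78 °C, in situ quench; Et3N, pentane, cold aq. NaHCO3
Reagents that add atoms: chlorotrimethylsilane, C[Si](C)(C)Cl
Why: Kinetic enolisation with an internal silyl quench: the hindered amide removes a proton from the unencumbered ring CH2 in preference to the tertiary acyloxy-bearing C–H, the ester offers no alpha-hydrogen, and immediate O-silylation prevents beta-elimination of the neighbouring silyloxy group and acyl transfer to the enolate oxygen.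

Step 7
Reactants: 12 trimethylsilyl enol ether of 11; 13 bromoform
Product: 15 2-bromocyclohex-2-en-1-one carrying the C4 tert-butyldimethylsilyloxy group trans to the C5 isopropyl group and the C6 silyl-protected enoate ester trans to isopropyl, via dibromocyclopropane 14 (not isolated)
Conditions: KOtBu, pentane, −30 °C to rt; aq. NaHCO3 work-up
Reagents that add atoms: none
Why: KOtBu deprotonates bromoform and alpha-elimination of bromide gives dibromocarbene, which adds in a concerted [2+1] cheletropic manner to the electron-rich C1=C3 silyl enol ether of 12 and closes the three-membered ring of 14 (new bonds C1–C2 and C2–C3). The siloxy lone pair then drives the two-electron disrotatory cyclopropyl-to-allyl cation opening in which the fusion bond C1–C3 breaks and the endo bromide leaves, so the six-membered ring arises by enlargement of the five-membered ring and not by a cyclisation; loss of the trimethylsilyl group from the silyloxocarbenium ion gives the conjugated 2-bromoenone 15. The closest known reaction type is the dihalocarbene ring expansion of cyclic silyl enol ethers to 2-halocycloalk-2-enones, which is especially easy for the strained bicyclo[3.1.0]hexane case. No stereocentre is created, because both former enol carbons end up trigonal, so the face of carbene attack is irrelevant and C4, C5 and C6 are untouched. The step needs only site selectivity and chemoselectivity: the position of the ketone and of the new carbon is fixed by the regiodefined enol ether from step 6, the nucleophilic enol ether outcompetes the electron-poor trisubstituted enoate alkene for the electrophilic carbene, and a non-polar medium at low temperature keeps the barely soluble alkoxide from attacking the hindered conjugated ester.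

Step 8
Reactants: 15 2-bromocyclohex-2-en-1-one with C4 tert-butyldimethylsilyloxy trans to isopropyl
Product: 16 the corresponding C4 alcohol (2-bromo-4-hydroxy enone; hydroxyl trans to isopropyl; tert-butyldiphenylsilyl ether retained)
Conditions: 48% aq. HF, MeCN, 0 °C
Reagents that add atoms: none
Why: Acid-type fluoride desilylation that discriminates by acid lability, cleaving the secondary tert-butyldimethylsilyl ether far faster than the primary tert-butyldiphenylsilyl ether while leaving the esters and the bromoenone alone.

Step 9
Reactants: 16 C4 alcohol; 17 propanoic acid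
Product: 18 2-bromo enone carrying the C4 propanoate cis to the C5 isopropyl group (C6 ester trans to isopropyl)
Conditions: PPh3, DIAD, THF, 0 °C to rt
Reagents that add atoms: none
Why: Mitsunobu esterification: the allylic alkoxyphosphonium ion is displaced by propanoate in an SN2 step with inversion, which turns the C4 oxygen from trans to cis relative to isopropyl, while anti elimination is unavailable because the C5 hydrogen is syn to the leaving group and SN2' attack would have to occur at the bromine-bearing carbon.

Step 10
Reactants: 18 2-bromo enone with C4 propanoate; 19 (tributylstannyl)methanol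
Product: 20 tert-butyldiphenylsilyl ether of the target (2-hydroxymethyl enone; side-chain primary alcohol still silylated)
Conditions: Pd2(dba)3 (5 mol %), AsPh3 (20 mol %), CuI (10 mol %), NMP, 50 °C
Reagents that add atoms: none
Why: Stille cross-coupling: zerovalent palladium inserts into the activated alkenyl C–Br bond of the alpha-bromoenone, the hydroxymethyl group is transferred from tin (helped by CuI) and reductive elimination forms the C2–C7 bond under neutral conditions that need no protection of the new alcohol.

Step 11
Reactants: 20 tert-butyldiphenylsilyl ether of the target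
Product: 21 (4S,5S,6R)-2-(hydroxymethyl)-6-[(E)-4-hydroxy-2-methylbut-2-enoyloxy]-5-isopropyl-4-(propanoyloxy)cyclohex-2-en-1-one (CNP0285949.1)
Conditions: HF·pyridine, pyridine, THF, 0 °C to rt
Reagents that add atoms: none
Why: Fluoride-mediated desilylation with pyridine-buffered HF, chosen over basic fluoride sources so that the base-sensitive diacyloxy enone neither undergoes acyl migration nor eliminates carboxylate toward a phenol.

**Compound list**

1 | (tert-butyldiphenylsilyloxy)acetaldehyde | O=CCO[Si](c1ccccc1)(c1ccccc1)C(C)(C)C | starting material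
2 | ethyl 2-(triphenylphosphoranylidene)propanoate | CCOC(=O)C(C)=P(c1ccccc1)(c1ccccc1)c1ccccc1 | starting material
3 | ethyl (E)-4-(tert-butyldiphenylsilyloxy)-2-methylbut-2-enoate | CCOC(=O)/C(C)=C/CO[Si](c1ccccc1)(c1ccccc1)C(C)(C)C | intermediate
4 | (E)-4-(tert-butyldiphenylsilyloxy)-2-methylbut-2-enoic acid | OC(=O)/C(C)=C/CO[Si](c1ccccc1)(c1ccccc1)C(C)(C)C | intermediate
5 | (R)-4-(tert-butyldimethylsilyloxy)cyclopent-2-en-1-one | O=C1C=C[C@H](O[Si](C)(C)C(C)(C)C)C1 | starting material
6 | isopropylmagnesium chloride | CC(C)[Mg]Cl | starting material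
7 | (3R,4R)-4-(tert-butyldimethylsilyloxy)-3-isopropyl-1-(trimethylsilyloxy)cyclopent-1-ene | CC(C)[C@@H]1C=C(O[Si](C)(C)C)C[C@H]1O[Si](C)(C)C(C)(C)C | intermediate
8 | siloxy epoxide of 7 (1-trimethylsilyloxy-6-oxabicyclo[3.1.0]hexane, epoxide oxygen anti to isopropyl) | CC(C)[C@@H]1[C@H]2O[C@@]2(O[Si](C)(C)C)C[C@H]1O[Si](C)(C)C(C)(C)C | intermediate
9 | all-trans 4-(tert-butyldimethylsilyloxy)-3-isopropyl-2-(trimethylsilyloxy)cyclopentan-1-one | CC(C)[C@@H]1[C@@H](O[Si](C)(C)C)C(=O)C[C@H]1O[Si](C)(C)C(C)(C)C | intermediate
10 | (2R,3R,4R)-4-(tert-butyldimethylsilyloxy)-2-hydroxy-3-isopropylcyclopentan-1-one | CC(C)[C@@H]1[C@@H](O)C(=O)C[C@H]1O[Si](C)(C)C(C)(C)C | intermediate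
11 | (1R,2R,3R)-3-(tert-butyldimethylsilyloxy)-2-isopropyl-5-oxocyclopentyl (E)-4-(tert-butyldiphenylsilyloxy)-2-methylbut-2-enoate | CC(C)[C@@H]1[C@@H](OC(=O)/C(C)=C/CO[Si](c2ccccc2)(c2ccccc2)C(C)(C)C)C(=O)C[C@H]1O[Si](C)(C)C(C)(C)C | intermediate
12 | trimethylsilyl enol ether of 11 toward the ring CH2 | CC(C)[C@@H]1[C@@H](OC(=O)/C(C)=C/CO[Si](c2ccccc2)(c2ccccc2)C(C)(C)C)C(O[Si](C)(C)C)=C[C@H]1O[Si](C)(C)C(C)(C)C | intermediate
13 | bromoform | BrC(Br)Br | starting material
14 | 6,6-dibromo-1-(trimethylsilyloxy)bicyclo[3.1.0]hexane from 12 (CBr2 drawn anti to the two flanking oxygen substituents; its configuration is without consequence) | CC(C)[C@@H]1[C@@H](OC(=O)/C(C)=C/CO[Si](c2ccccc2)(c2ccccc2)C(C)(C)C)[C@]3(O[Si](C)(C)C)C(Br)(Br)[C@@H]3[C@H]1O[Si](C)(C)C(C)(C)C | intermediate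
15 | 2-bromo-4-(tert-butyldimethylsilyloxy)-5-isopropyl-6-[(E)-4-(tert-butyldiphenylsilyloxy)-2-methylbut-2-enoyloxy]cyclohex-2-en-1-one (C4–O and C6–O both trans to isopropyl) | CC(C)[C@@H]1[C@@H](OC(=O)/C(C)=C/CO[Si](c2ccccc2)(c2ccccc2)C(C)(C)C)C(=O)C(Br)=C[C@H]1O[Si](C)(C)C(C)(C)C | intermediate
16 | 2-bromo-4-hydroxy analogue of 15 (hydroxyl trans to isopropyl) | CC(C)[C@@H]1[C@@H](OC(=O)/C(C)=C/CO[Si](c2ccccc2)(c2ccccc2)C(C)(C)C)C(=O)C(Br)=C[C@H]1O | intermediate
17 | propanoic acid | CCC(=O)O | starting material
18 | 2-bromo-4-(propanoyloxy) enone (propanoate cis to isopropyl, C6 ester trans) | CC(C)[C@@H]1[C@@H](OC(=O)/C(C)=C/CO[Si](c2ccccc2)(c2ccccc2)C(C)(C)C)C(=O)C(Br)=C[C@@H]1OC(=O)CC | intermediate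
19 | (tributylstannyl)methanol | CCCC[Sn](CCCC)(CCCC)CO | starting material
20 | tert-butyldiphenylsilyl ether of the target (2-hydroxymethyl enone) | CC(C)[C@@H]1[C@@H](OC(=O)/C(C)=C/CO[Si](c2ccccc2)(c2ccccc2)C(C)(C)C)C(=O)C(CO)=C[C@@H]1OC(=O)CC | intermediate
21 | (4S,5S,6R)-2-(hydroxymethyl)-6-[(E)-4-hydroxy-2-methylbut-2-enoyloxy]-5-isopropyl-4-(propanoyloxy)cyclohex-2-en-1-one | CCC(=O)O[C@H]1C=C(CO)C(=O)[C@H](OC(=O)/C(C)=C/CO)[C@H]1C(C)C | target

**Step count and risks**

Total step count: 11. Longest linear sequence: 9 steps (5 to 21, steps 3 to 11); the side-chain acid 4 takes 2 further steps.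

Steps most likely to fail:

1. Step 7 (ring expansion). tert-Butoxide may attack the enoate ester or strip the silyl group from the enol ether faster than the carbene is captured, and the dibromocyclopropane may open only sluggishly. The fallback runs the same ring growth before the ester is present. It sets out from 10: the hydroxyl is silylated (Et3SiCl, imidazole, DMF) to 4-(tert-butyldimethylsilyloxy)-3-isopropyl-2-(triethylsilyloxy)cyclopentanone F1. This is enolised with LiN(iPr)2/TMSCl at −78 °C to the trimethylsilyl enol ether F2, a case in which alpha-silyloxy ketones reliably enolise away from the oxygen. Bromoform/KOtBu then acts on this ester-free substrate and gives the dibromocyclopropane F3, which opens in the flask to the bis-silyl 2-bromoenone F4. Buffered HF·pyridine at 0 °C removes the triethylsilyl ether selectively to the 6-hydroxy bromoenone F5, and carbodiimide/DMAP esterification with 4 returns to the route at 15.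

2. Step 9 (Mitsunobu). The weakly acidic propanoic acid may protonate the betaine too slowly, and the carboxylate has to enter on the face of the adjacent isopropyl group, so the alkoxyphosphonium ion may be diverted to acyl transfer with retention or to decomposition. The fallback separates inversion from acylation and sets out from 16. A Mitsunobu reaction with the smaller and more acidic formic acid (PPh3, DIAD, THF) gives the inverted formate F6. Mild methanolysis (KHCO3, MeOH, 0 °C), which the other two esters tolerate, gives the inverted 4-hydroxy bromoenone F7. Acylation with propanoic anhydride (pyridine, catalytic DMAP, CH2Cl2, 0 °C) returns to the route at 18.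

3. Step 10 (Stille coupling). Zerovalent palladium may ionise the allylic C4 propanoate, leading through a pi-allyl complex to elimination and aromatisation, in competition with insertion into the C–Br bond; slow transfer of the hydroxymethyl group may also end in protodebromination. The fallback couples before any allylic ester exists and sets out from 15. Stille hydroxymethylation with 19 gives the 2-hydroxymethyl enone F8 with the C4 silyl ether still in place. The new primary alcohol is capped (tert-butyldiphenylsilyl chloride, imidazole) to the bis(tert-butyldiphenylsilyl) ether F9. Aqueous HF in MeCN removes the secondary tert-butyldimethylsilyl group to the C4 alcohol F10, and Mitsunobu esterification with 17 gives the inverted propanoate F11. HF·pyridine removes both primary silyl ethers and returns to the route at 21.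

**Further compounds**

F1 | step 7 | all-trans 4-(tert-butyldimethylsilyloxy)-3-isopropyl-2-(triethylsilyloxy)cyclopentan-1-one | CC(C)[C@@H]1[C@@H](O[Si](CC)(CC)CC)C(=O)C[C@H]1O[Si](C)(C)C(C)(C)C
F2 | step 7 | trimethylsilyl enol ether of F1 toward the ring CH2 | CC(C)[C@@H]1[C@@H](O[Si](CC)(CC)CC)C(O[Si](C)(C)C)=C[C@H]1O[Si](C)(C)C(C)(C)C
F3 | step 7 | 6,6-dibromo-1-(trimethylsilyloxy)bicyclo[3.1.0]hexane from F2 (not isolated) | CC(C)[C@@H]1[C@@H](O[Si](CC)(CC)CC)[C@]2(O[Si](C)(C)C)C(Br)(Br)[C@@H]2[C@H]1O[Si](C)(C)C(C)(C)C
F4 | step 7 | 2-bromo-4-(tert-butyldimethylsilyloxy)-5-isopropyl-6-(triethylsilyloxy)cyclohex-2-en-1-one (both oxygens trans to isopropyl) | CC(C)[C@@H]1[C@@H](O[Si](CC)(CC)CC)C(=O)C(Br)=C[C@H]1O[Si](C)(C)C(C)(C)C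
F5 | step 7 | 2-bromo-4-(tert-butyldimethylsilyloxy)-6-hydroxy-5-isopropylcyclohex-2-en-1-one | CC(C)[C@@H]1[C@@H](O)C(=O)C(Br)=C[C@H]1O[Si](C)(C)C(C)(C)C
F6 | step 9 | C4 formate of the 2-bromo enone, formate cis to isopropyl | CC(C)[C@@H]1[C@@H](OC(=O)/C(C)=C/CO[Si](c2ccccc2)(c2ccccc2)C(C)(C)C)C(=O)C(Br)=C[C@@H]1OC=O
F7 | step 9 | 2-bromo-4-hydroxy enone with hydroxyl cis to isopropyl (C4 epimer of 16) | CC(C)[C@@H]1[C@@H](OC(=O)/C(C)=C/CO[Si](c2ccccc2)(c2ccccc2)C(C)(C)C)C(=O)C(Br)=C[C@@H]1O
F8 | step 10 | 2-(hydroxymethyl) enone with C4 tert-butyldimethylsilyloxy trans to isopropyl | CC(C)[C@@H]1[C@@H](OC(=O)/C(C)=C/CO[Si](c2ccccc2)(c2ccccc2)C(C)(C)C)C(=O)C(CO)=C[C@H]1O[Si](C)(C)C(C)(C)C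
F9 | step 10 | C7 tert-butyldiphenylsilyl ether of F8 | CC(C)[C@@H]1[C@@H](OC(=O)/C(C)=C/CO[Si](c2ccccc2)(c2ccccc2)C(C)(C)C)C(=O)C(CO[Si](c2ccccc2)(c2ccccc2)C(C)(C)C)=C[C@H]1O[Si](C)(C)C(C)(C)C
F10 | step 10 | C4 alcohol from F9 (hydroxyl trans to isopropyl) | CC(C)[C@@H]1[C@@H](OC(=O)/C(C)=C/CO[Si](c2ccccc2)(c2ccccc2)C(C)(C)C)C(=O)C(CO[Si](c2ccccc2)(c2ccccc2)C(C)(C)C)=C[C@H]1O
F11 | step 10 | bis(tert-butyldiphenylsilyl) ether of the target (C4 propanoate cis to isopropyl) | CC(C)[C@@H]1[C@@H](OC(=O)/C(C)=C/CO[Si](c2ccccc2)(c2ccccc2)C(C)(C)C)C(=O)C(CO[Si](c2ccccc2)(c2ccccc2)C(C)(C)C)=C[C@@H]1OC(=O)CC
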